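**Plan**

- Retrosynthetic cuts, in order: the two O–benzyl bonds; the N–S bond and C1–H of an N-tosyl-1,2-dihydroisoquinoline (aromatisation); the C3=C4 bond of the pyridine ring (enamide–styrene ring-closing metathesis); the N-isopropenyl group (from N-acetyl); C1–CH3 (Grignard addition to a sulfinyl aldimine); the C4a–vinyl bond and the C7–C1' biaryl bond (two Suzuki couplings on one benzaldehyde); the phenol ring of the naphthalene (anionic annulation of an o-allylbenzamide).
- Enabling feature: ring A (C1, N2, C3, C4, C4a, C8a) has one carbon–carbon bond lying wholly outside the benzo ring, C3=C4. With C1 kept sp3 and N2 sulfonylated, that bond is an ordinary enamide alkene that metathesis can make, and the sp3 C1 beside C8a, C8 and C7 is a removable stereocentre next to the C7–C1' axis.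
- Forward order: the naphthalene ring is built first (steps 1–3), the biaryl bond follows (step 9), the vinyl group and the C1 amine branch are set on the preformed benzene ring, and the pyridine ring closes last (step 16) and is aromatised (step 17).
- Stereochemistry: C1 is set (S) by methyl Grignard addition under control of (R)-tert-butanesulfinamide. The axis forms racemic in the Suzuki step and is resolved as atropo-diastereomers after ring closure; C1 is then erased with the sulfinate.

Key step: step 16

Assumption: the target SMILES (4'-OMe, 5'-OH, 8-OH) is taken as written; it cannot show the C7–C1' axis, which is assumed to be M for the ent series. Since both atropo-diastereomers are separated in step 16, the other sense is equally available.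

**Route**

Step 1
Reactants: 1 2-methoxy-4-methylbenzoic acid
Product: 3 N,N-diethyl-2-methoxy-4-methylbenzamide, via acid chloride 2 (not isolated)
Conditions: (COCl)2, DMF (cat.), CH2Cl2, 0 °C to rt; evaporate; Et2NH, Et3N, CH2Cl2, 0 °C
Reagents that add atoms: diethylamine CCNCC
Why: Vilsmeier-catalysed acid chloride formation followed by Schotten–Baumann-type amidation is routine and installs the tertiary amide that directs the metalation of step 2 and supplies the acylating carbon of step 3.

Step 2
Reactants: 3 N,N-diethyl-2-methoxy-4-methylbenzamide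
Product: 6 2-allyl-N,N-diethyl-6-methoxy-4-methylbenzamide, via aryllithium 4 (not isolated), via arylmagnesium bromide 5 (not isolated)
Conditions: s-BuLi, TMEDA, THF, −78 °C; MgBr2·OEt2, −78 to 0 °C; allyl bromide, 0 °C to rt
Reagents that add atoms: allyl bromide C=CCBr
Why: Directed ortho-metalation takes place at C6, the only position ortho to the dominant amide director (C3 is wedged between OMe and CH3), and transmetalation to magnesium allows clean allylation of the aryl anion.

Step 3
Reactants: 6 2-allyl-N,N-diethyl-6-methoxy-4-methylbenzamide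
Product: 7 8-methoxy-6-methylnaphthalen-1-ol
Conditions: LiN(iPr)2 (2.2 equiv), THF, −78 °C to rt; aq. NH4Cl
Reagents that add atoms: none
Why: Anionic ring annulation of an o-allylbenzamide: deprotonation of the benzylic–allylic CH2 gives a delocalised anion whose terminal carbon acylates on the neighbouring amide, and loss of diethylamide with enolisation gives the 1-naphthol with C8 OMe, C6 CH3 and C1 OH fixed by the benzamide.

Step 4
Reactants: 7 8-methoxy-6-methylnaphthalen-1-ol
Product: 8 1-(benzyloxy)-8-methoxy-6-methylnaphthalene
Conditions: BnBr, K2CO3, DMF, 60 °C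
Reagents that add atoms: benzyl bromide BrCc1ccccc1
Why: Williamson etherification of the naphthoxide masks the later 5'-OH as a benzyl ether that survives organolithium, palladium, titanium, ruthenium and strong-base steps.

Step 5
Reactants: 8 1-(benzyloxy)-8-methoxy-6-methylnaphthalene
Product: 9 5-(benzyloxy)-1-bromo-4-methoxy-2-methylnaphthalene
Conditions: NBS (1.0 equiv), MeCN, 0 °C, dark
Reagents that add atoms: N-bromosuccinimide O=C1CCC(=O)N1Br
Why: Electrophilic aromatic bromination should go to the α-position that is para to the methoxy group and ortho to the methyl group, since it is more activated than the α-position para to the benzyloxy group alone.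

Step 6
Reactants: 9 5-(benzyloxy)-1-bromo-4-methoxy-2-methylnaphthalene
Product: 12 [5-(benzyloxy)-4-methoxy-2-methylnaphthalen-1-yl]boronic acid, via naphthyllithium 10 (not isolated), via lithium trimethoxyborate 11 (not isolated)
Conditions: n-BuLi, THF, −78 °C; B(OMe)3, −78 °C to rt; 1 M HCl
Reagents that add atoms: trimethyl borate COB(OC)OC; water O
Why: Bromine–lithium exchange is fast at −78 °C and leaves the benzyl ether alone, and trapping with the borate followed by hydrolysis gives the boronic acid for the hindered coupling.

Step 7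
Reactants: 13 2-bromo-5-chlorophenol
Product: 14 3-bromo-6-chloro-2-hydroxybenzaldehyde
Conditions: MgCl2, Et3N, (CH2O)n, THF, reflux; 1 M HCl
Reagents that add atoms: formaldehyde (as paraformaldehyde) C=O
Why: Magnesium-mediated ortho-formylation of phenols (Casnati–Skattebøl type) hydroxymethylates the magnesium phenoxide only ortho to oxygen, C6 is the single free ortho position, and a second formaldehyde accepts hydride to give the aldehyde.

Step 8
Reactants: 14 3-bromo-6-chloro-2-hydroxybenzaldehyde
Product: 15 2-(benzyloxy)-3-bromo-6-chlorobenzaldehyde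
Conditions: BnBr, K2CO3, DMF, rt
Reagents that add atoms: benzyl bromide BrCc1ccccc1
Why: Williamson etherification of the acidic salicylaldehyde hydroxyl is standard and fixes the later C8 oxygen as its benzyl ether.

Step 9
Reactants: 12 [5-(benzyloxy)-4-methoxy-2-methylnaphthalen-1-yl]boronic acid; 15 2-(benzyloxy)-3-bromo-6-chlorobenzaldehyde
Product: 16 2-(benzyloxy)-3-[5-(benzyloxy)-4-methoxy-2-methylnaphthalen-1-yl]-6-chlorobenzaldehyde (racemic at the axis)
Conditions: Pd(PPh3)4 (5 mol%), K3PO4, DME/H2O, 85 °C; 12 in excess (1.5 equiv)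
Reagents that add atoms: none
Why: Suzuki–Miyaura coupling in which PPh3-ligated zerovalent palladium inserts into the C–Br bond far faster than into the C–Cl bond, so the chloride is kept for step 10 while the hindered boronic acid transmetalates under aqueous phosphate conditions.

Step 10
Reactants: 16 2-(benzyloxy)-3-[5-(benzyloxy)-4-methoxy-2-methylnaphthalen-1-yl]-6-chlorobenzaldehyde
Product: 17 2-(benzyloxy)-3-[5-(benzyloxy)-4-methoxy-2-methylnaphthalen-1-yl]-6-vinylbenzaldehyde (racemic at the axis)
Conditions: vinylboronic acid pinacol ester, Pd(OAc)2 (5 mol%), SPhos (10 mol%), K3PO4, dioxane/H2O, 90 °C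
Reagents that add atoms: vinylboronic acid pinacol ester C=CB1OC(C)(C)C(C)(C)O1
Why: Suzuki–Miyaura vinylation in which the electron-rich biarylphosphine allows oxidative addition into the aryl chloride, itself activated by the ortho formyl group.

Step 11
Reactants: 17 2-(benzyloxy)-3-[5-(benzyloxy)-4-methoxy-2-methylnaphthalen-1-yl]-6-vinylbenzaldehyde; 18 (R)-tert-butanesulfinamide
Product: 19 (R,E)-N-{[2-(benzyloxy)-3-(5-benzyloxy-4-methoxy-2-methylnaphthalen-1-yl)-6-vinylphenyl]methylidene}-2-methylpropane-2-sulfinamide (both axial configurations)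
Conditions: Ti(OEt)4, THF, 50 °C
Reagents that add atoms: none
Why: Ellman condensation, in which Ti(OEt)4 acts as Lewis acid and water scavenger and gives the (E)-sulfinyl aldimine even from a di-ortho-substituted benzaldehyde.

Step 12
Reactants: 19 the (R)-sulfinyl aldimine
Product: 20 (R)-N-[(1S)-1-{2-(benzyloxy)-3-[5-(benzyloxy)-4-methoxy-2-methylnaphthalen-1-yl]-6-vinylphenyl}ethyl]-2-methylpropane-2-sulfinamide (both axial configurations)
Conditions: MeMgBr, CH2Cl2, −48 °C; aq. NH4Cl; chromatography to remove the minor C1 epimers
Reagents that add atoms: methylmagnesium bromide C[Mg]Br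
Why: Ellman Grignard addition in which magnesium bound to the sulfinyl oxygen delivers methyl through a chair-like six-membered transition state with tert-butyl equatorial, which for the (R)-sulfinyl (E)-aldimine sets the (S) configuration at C1.

Step 13
Reactants: 20 the (R,1S)-sulfinamide
Product: 22 N-[(1S)-1-{2-(benzyloxy)-3-[5-(benzyloxy)-4-methoxy-2-methylnaphthalen-1-yl]-6-vinylphenyl}ethyl]-4-methylbenzenesulfonamide (both axial configurations), via amine hydrochloride 21 (not isolated)
Conditions: 4 M HCl in dioxane, MeOH, rt; evaporate; TsCl, Et3N, DMAP (cat.), CH2Cl2, 0 °C to rt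
Reagents that add atoms: p-toluenesulfonyl chloride Cc1ccc(S(=O)(=O)Cl)cc1
Why: Acid cleaves the N–S bond by sulfinyl transfer to methanol and the freed primary amine is sulfonylated under standard conditions, neither event touching the C1 centre or the styrene.

Step 14
Reactants: 22 the (1S)-N-tosyl amine
Product: 23 N-[(1S)-1-{2-(benzyloxy)-3-[5-(benzyloxy)-4-methoxy-2-methylnaphthalen-1-yl]-6-vinylphenyl}ethyl]-N-tosylacetamide (both axial configurations)
Conditions: NaH, THF, 0 °C; AcCl, 0 °C to rt
Reagents that add atoms: acetyl chloride CC(=O)Cl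
Why: N-acylation of a sulfonamide anion with an acid chloride, as in the acylation of sultam auxiliaries, in which the small acetyl chloride reaches the hindered nitrogen and the C1 proton is far too weakly acidic to be removed.

Step 15
Reactants: 23 the (1S)-N-acetyl-N-tosyl amine
Product: 24 4-methyl-N-(prop-1-en-2-yl)-N-[(1S)-1-{2-(benzyloxy)-3-[5-(benzyloxy)-4-methoxy-2-methylnaphthalen-1-yl]-6-vinylphenyl}ethyl]benzenesulfonamide (both axial configurations)
Conditions: Cp2TiMe2 (3 equiv), toluene, 70 °C, dark; filtration through basic alumina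
Reagents that add atoms: dimethyltitanocene [CH3-].[CH3-].[Ti+4].c1cc[cH-]c1.c1cc[cH-]c1
Why: Petasis methylenation in which Cp2TiMe2 loses methane to Cp2Ti=CH2, which adds to the electrophilic imide-like carbonyl of the N-acylsulfonamide and collapses through an oxatitanacyclobutane to the enamide, a transformation known for N-acyl sulfonamides that carry alkenes.

Step 16
Reactants: 24 the (1S)-N-isopropenyl-N-tosyl amine
Product: 25 (M,1S)-8-(benzyloxy)-7-[5-(benzyloxy)-4-methoxy-2-methylnaphthalen-1-yl]-1,3-dimethyl-2-tosyl-1,2-dihydroisoquinoline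
Conditions: second-generation Grubbs catalyst RuCl2(=CHPh)(PCy3)(H2IMes) (10 mol%), toluene (0.005 M), 80 °C; the (M,1S) and (P,1S) atropo-diastereomers are then separated on Et3N-deactivated silica
Reagents that add atoms: none
Why: The ruthenium benzylidene first exchanges with the monosubstituted styrene alkene, and the resulting aryl carbene adds across the 1,1-disubstituted enamide alkene to a ruthenacyclobutane whose cycloreversion gives the trisubstituted C3=C4 bond and a ruthenium methylidene that continues the cycle with loss of ethylene. The closest known reaction type is the enamide–olefin ring-closing metathesis of N-sulfonyl enamides to dihydroquinolines and 1,2-dihydroisoquinolines with this catalyst. Ring A closes as a six-membered ring by intramolecular [2+2] cycloaddition and cycloreversion between two alkene termini held ortho to each other on the benzene ring. No stereocentre is formed, and the (S)-C1 centre and the biaryl axis are spectators. The step needs ring closure to outrun styrene homodimerisation and catalyst decay; high dilution, the ortho placement of both alkenes, and the sulfonyl group, which keeps the enamide nitrogen from binding ruthenium or stabilising a heteroatom-substituted carbene, are expected to secure this.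

Step 17
Reactants: 25 the (M,1S)-N-tosyl-1,2-dihydroisoquinoline
Product: 26 (M)-8-(benzyloxy)-7-[5-(benzyloxy)-4-methoxy-2-methylnaphthalen-1-yl]-1,3-dimethylisoquinoline
Conditions: KOtBu (3 equiv), tBuOH/THF, 60 °C
Reagents that add atoms: none
Why: Base-induced 1,2-elimination of sulfinate (E1cB, as in the Jackson variant of the Pomeranz–Fritsch synthesis), in which tert-butoxide removes the benzylic C1 proton, the anion expels p-toluenesulfinate from nitrogen, and the gain of isoquinoline aromaticity drives the step and erases C1 while the hindered axis stays fixed.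

Step 18
Reactants: 26 the (M)-dibenzyl ether
Product: 27 (M)-7-(5-hydroxy-4-methoxy-2-methylnaphthalen-1-yl)-1,3-dimethylisoquinolin-8-ol (target)
Conditions: H2 (1 atm), 10% Pd/C, EtOAc/MeOH, rt
Reagents that add atoms: none
Why: Catalytic hydrogenolysis cleaves both benzyl aryl ethers under conditions that leave the isoquinoline and naphthalene rings, the methyl ether and the axis intact.

**Compound list**

1 | 2-methoxy-4-methylbenzoic acid | COc1cc(C)ccc1C(=O)O | starting material
2 | 2-methoxy-4-methylbenzoyl chloride | COc1cc(C)ccc1C(=O)Cl | intermediate (not isolated)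
3 | N,N-diethyl-2-methoxy-4-methylbenzamide | CCN(CC)C(=O)c1ccc(C)cc1OC | intermediate
4 | 6-lithio-N,N-diethyl-2-methoxy-4-methylbenzamide | CCN(CC)C(=O)c1c([Li])cc(C)cc1OC | intermediate (not isolated)
5 | [2-(diethylcarbamoyl)-3-methoxy-5-methylphenyl]magnesium bromide | CCN(CC)C(=O)c1c([Mg]Br)cc(C)cc1OC | intermediate (not isolated)
6 | 2-allyl-N,N-diethyl-6-methoxy-4-methylbenzamide | C=CCc1cc(C)cc(OC)c1C(=O)N(CC)CC | intermediate
7 | 8-methoxy-6-methylnaphthalen-1-ol | COc1cc(C)cc2cccc(O)c12 | intermediate
8 | 1-(benzyloxy)-8-methoxy-6-methylnaphthalene | COc1cc(C)cc2cccc(OCc3ccccc3)c12 | intermediate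
9 | 5-(benzyloxy)-1-bromo-4-methoxy-2-methylnaphthalene | COc1cc(C)c(Br)c2cccc(OCc3ccccc3)c12 | intermediate
10 | [5-(benzyloxy)-4-methoxy-2-methylnaphthalen-1-yl]lithium | COc1cc(C)c([Li])c2cccc(OCc3ccccc3)c12 | intermediate (not isolated)
11 | lithium [5-(benzyloxy)-4-methoxy-2-methylnaphthalen-1-yl]trimethoxyborate | [Li+].COc1cc(C)c([B-](OC)(OC)OC)c2cccc(OCc3ccccc3)c12 | intermediate (not isolated)
12 | [5-(benzyloxy)-4-methoxy-2-methylnaphthalen-1-yl]boronic acid | COc1cc(C)c(B(O)O)c2cccc(OCc3ccccc3)c12 | intermediate
13 | 2-bromo-5-chlorophenol | Oc1cc(Cl)ccc1Br | starting material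
14 | 3-bromo-6-chloro-2-hydroxybenzaldehyde | O=Cc1c(Cl)ccc(Br)c1O | intermediate
15 | 2-(benzyloxy)-3-bromo-6-chlorobenzaldehyde | O=Cc1c(Cl)ccc(Br)c1OCc1ccccc1 | intermediate
16 | 2-(benzyloxy)-3-[5-(benzyloxy)-4-methoxy-2-methylnaphthalen-1-yl]-6-chlorobenzaldehyde, racemic at the axis | O=Cc1c(Cl)ccc(-c2c(C)cc(OC)c3c(OCc4ccccc4)cccc23)c1OCc1ccccc1 | intermediate
17 | 2-(benzyloxy)-3-[5-(benzyloxy)-4-methoxy-2-methylnaphthalen-1-yl]-6-vinylbenzaldehyde, racemic at the axis | C=Cc1ccc(-c2c(C)cc(OC)c3c(OCc4ccccc4)cccc23)c(OCc2ccccc2)c1C=O | intermediate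
18 | (R)-tert-butanesulfinamide | CC(C)(C)[S@@](=O)N | starting material
19 | (R,E)-N-sulfinyl aldimine of 17, both axial configurations | CC(C)(C)[S@@](=O)/N=C/c1c(C=C)ccc(-c2c(C)cc(OC)c3c(OCc4ccccc4)cccc23)c1OCc1ccccc1 | intermediate
20 | (R)-N-[(1S)-1-arylethyl]-2-methylpropane-2-sulfinamide (aryl = 2-benzyloxy-3-naphthyl-6-vinylphenyl), both axial configurations | CC(C)(C)[S@@](=O)N[C@@H](C)c1c(C=C)ccc(-c2c(C)cc(OC)c3c(OCc4ccccc4)cccc23)c1OCc1ccccc1 | intermediate
21 | (1S)-1-{2-(benzyloxy)-3-[5-(benzyloxy)-4-methoxy-2-methylnaphthalen-1-yl]-6-vinylphenyl}ethanaminium chloride | [NH3+][C@@H](C)c1c(C=C)ccc(-c2c(C)cc(OC)c3c(OCc4ccccc4)cccc23)c1OCc1ccccc1.[Cl-] | intermediate (not isolated)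
22 | N-[(1S)-1-arylethyl]-4-methylbenzenesulfonamide, both axial configurations | Cc1ccc(S(=O)(=O)N[C@@H](C)c2c(C=C)ccc(-c3c(C)cc(OC)c4c(OCc5ccccc5)cccc34)c2OCc2ccccc2)cc1 | intermediate
23 | N-[(1S)-1-arylethyl]-N-tosylacetamide, both axial configurations | CC(=O)N([C@@H](C)c1c(C=C)ccc(-c2c(C)cc(OC)c3c(OCc4ccccc4)cccc23)c1OCc1ccccc1)S(=O)(=O)c1ccc(C)cc1 | intermediate
24 | 4-methyl-N-(prop-1-en-2-yl)-N-[(1S)-1-arylethyl]benzenesulfonamide, both axial configurations (metathesis precursor) | C=C(C)N([C@@H](C)c1c(C=C)ccc(-c2c(C)cc(OC)c3c(OCc4ccccc4)cccc23)c1OCc1ccccc1)S(=O)(=O)c1ccc(C)cc1 | intermediate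
25 | (M,1S)-8-(benzyloxy)-7-[5-(benzyloxy)-4-methoxy-2-methylnaphthalen-1-yl]-1,3-dimethyl-2-tosyl-1,2-dihydroisoquinoline | C[C@@H]1N(S(=O)(=O)c2ccc(C)cc2)C(C)=Cc2ccc(-c3c(C)cc(OC)c4c(OCc5ccccc5)cccc34)c(OCc3ccccc3)c12 | intermediate
26 | (M)-8-(benzyloxy)-7-[5-(benzyloxy)-4-methoxy-2-methylnaphthalen-1-yl]-1,3-dimethylisoquinoline | Cc1cc2ccc(-c3c(C)cc(OC)c4c(OCc5ccccc5)cccc34)c(OCc3ccccc3)c2c(C)n1 | intermediate
27 | (M)-7-(5-hydroxy-4-methoxy-2-methylnaphthalen-1-yl)-1,3-dimethylisoquinolin-8-ol | COc1cc(C)c(-c2ccc3cc(C)nc(C)c3c2O)c2cccc(O)c12 | target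

**Count and risks**

Total step count: 18. Longest linear sequence: 16 steps (steps 1–6, then 9–18).

Steps most likely to fail:

1. Step 16. The ruthenium carbene may decay, or be held on the enamide carbon as an unreactive heteroatom-stabilised carbene, before the slow closure onto the 1,1-disubstituted alkene, so that intermolecular styrene dimerisation takes over. The fallback sets out from 23 and comes back at 25. The N-acetyl sulfonamide is cyclised directly by titanium-mediated carbonyl–olefin metathesis with a reduced titanium ethylidene (TiCl4, Zn, PbCl2 (cat.), TMEDA, CH3CHBr2, THF/CH2Cl2, 65 °C), a known way to close cyclic enamides from olefinic amides. It forms the same C3=C4 bond without passing through 24, and the atropo-diastereomers of 25 are separated as before. No new compound arises on this path (F0).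

2. Step 17. Removal of the tertiary, crowded C1 proton may be too slow for sulfinate to be expelled, and prolonged heating in strong base would then erode the material. The fallback sets out from 25 and comes back at 26. The N–S bond is cleaved reductively with Mg in MeOH under sonication to give (M,1S)-8-(benzyloxy)-7-[5-(benzyloxy)-4-methoxy-2-methylnaphthalen-1-yl]-1,3-dimethyl-1,2-dihydroisoquinoline F1. This is then dehydrogenated with MnO2 in CH2Cl2 at rt to the isoquinoline 26.

3. Step 15. Methylenation of the crowded imide carbonyl may stall, or the acid-sensitive enamide may hydrolyse back to the sulfonamide during isolation. The fallback sets out from 22 and comes back at 24. The sulfonamide nitrogen is alkenylated directly with 2-bromopropene in a copper-catalysed Goldberg-type coupling (CuI, N,N'-dimethylethylenediamine, Cs2CO3, dioxane, sealed tube, 100 °C), which bypasses 23. No new compound arises on this path (F0).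

Further compounds
F0 | step 16 | none | none
F1 | step 17 | (M,1S)-8-(benzyloxy)-7-[5-(benzyloxy)-4-methoxy-2-methylnaphthalen-1-yl]-1,3-dimethyl-1,2-dihydroisoquinoline | C[C@@H]1NC(C)=Cc2ccc(-c3c(C)cc(OC)c4c(OCc5ccccc5)cccc34)c(OCc3ccccc3)c12
F0 | step 15 | none | none
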